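If a flask ends with its D gone, ask how the D split on the way, not how fast it went.

| flask | D | remark | time |
|---|---|---|---|
| birch | 0.39 M | run made earlier |  |
| ash | 1.5 M | run made earlier |  |
| flask | 0.77 M |  | 6.0 min |

* at 6.0 min, what has stopped the reaction, if anything has (forward and back rates have come level / all of D has reacted / it is still moving)
* part of the D gone at 6.0 min
* the E standing at 6.0 min, as a percentage of the D charged
* amount of G if the flask were left three thousand times as long, in percent of the D charged

- in percentages every species weighs as the D in it: one Q counts as two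
- the earlier runs were read with a standard deviation of 0.5 percentage points
- steps thought possible: D <-> G; G <-> Z; Z <-> D; 2 D -> Q; G -> E
- the reaction counts as stopped when no species that holds the D changes by six tenths of a point or more over the second half of the time
- a reading of G is of its free form alone
- a reading of D is of its free form alone

| run | time / min | D / % | E / % | G / % |
|---|---|---|---|---|
| birch | 0.667 | 6.7 | 64.9 | 1.9 |
| birch | 1.33 | 2.1 | 75.5 | 0.3 |
| birch | 2.00 | 0.6 | 76.2 | 0 |
| birch | 3.00 | 0 | 76.2 | 0 |
| birch | 4.00 | 0 | 75.9 | 0.1 |
| ash | 0.333 | 10.8 | 33.2 | 3.8 |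
| ash | 0.833 | 1.1 | 44.9 | 0.8 |
| ash | 1.50 | 0.7 | 49.2 | 0 |
| ash | 2.50 | 0.8 | 48.8 | 0 |
| ash | 4.00 | 0.3 | 49.2 | 0 |

(each reading ± 0.5 percentage points)

Read the first rows. In birch, G shows 1.9% at 0.667 min, while E already stands at 64.9%. That one low reading proves no steady stock of G and Z, so claim none. Suppose instead, as a trial form, that the way towards E goes with c_D to the first power, and let ash judge it.

Now read the last rows. E ends at 76.2% in birch and lower in ash, at 49.2%. Take this as a competing route of higher order, 2 D -> Q.

Each D then goes towards E with chance one over (one + s·c_D). Sum that as c_D falls to zero: E ends at the logarithm of (one + a), over a, where a is s times the starting c_D.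

Solve this for birch's last E: 1.75 M⁻¹. This is the split constant, a selectivity factor fitted to birch's E and not reckoned from any step: D lost to Q per D lost towards E, per unit of c_D.

Test it on ash, which played no part in it: a is 2.63, so E is 49.0%, against the 49.2% read. For the flask, a is 1.35, so E is 63.3%.

The forecast says all of D has reacted, with 100% of D gone (99.3% to 100%), E at 63.3% (61.5% to 65%) and long-term G at 0% (0% to 0.3%). Its ground is that E “competes with second-order dimerisation to Q”.

The flask gives all of D has reacted, 100% of D gone, E at 63.2% and long-term G at 0%.

    D ⇌ G (K = 1.28, k = 0.0247 s⁻¹)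
    G ⇌ Z (K = 0.351, k = 0.0655 s⁻¹)
    Z ⇌ D (k = 0.579 s⁻¹)
    2 D → Q (k = 0.0793 M⁻¹ s⁻¹)
    G → E (k = 0.240 s⁻¹)

At 0.245 min, the passing of 2 D into Q uses D at 0.98 of the forward rate of D into G. The split constant gave 63.3% for this flask, which stands at 63.2%. Carried to the neighbour with 1.9 M of D, it gives a of 3.33 and E of 44.0%; that neighbour stands at 43.9%.

The data were generated by integration from invented constants; the scatter is artificial.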